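Cuts (eudesmane numbering): the O6–angeloyl bond, C11=C13 and the two silyl ethers come off first. C6–OH then goes back to C6=O, and C5–C6 and C9–C10 of the cyclohexene (ring B) are cut together.
Enabling feature: ring B has its tetrasubstituted C5=C10 olefin next to the C6 carbinol and has C9 as its only CH2. It is therefore a reduced 2,3-disubstituted cyclohex-2-enone, the retron for inserting the alkyne C5≡C10 into the C6(O)–C9 bond of the cyclobutanone C6–C7–C8–C9 cis-fused to the γ-lactone.
Forward: a ketene–enol ether (2+2) and lactonisation give the lactone-fused four-membered ring, and citronellene gives the chiral alkyne. A nickel-catalysed two-atom ring expansion joins the halves and creates ring B. C6 reduction, C13 methylenation, angeloylation and desilylation follow.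
Stereochemistry: C4 comes from (S)-β-citronellene. C7/C8 (cis) come from the Z-enol ether geometry and a removable (S)-1-arylethyl auxiliary on O8. C6 is set by CBS reduction, and the Z-olefin of the ester comes from angelic acid.

Key step: step 10

Remark: eudesmane numbering is used throughout (ring B = C5–C10; C4 = side-chain stereocentre; C11–C13 = lactone carbons; C14 = CH2O on C10); (S)-β-citronellene, (S)-1-(2,4,6-triisopropylphenyl)ethanol and angelic acid are taken as commercial in high isomeric purity.

Step 1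
Reactants: 1 (S)-β-citronellene [(3S)-3,7-dimethylocta-1,6-diene]
Product: 2 (4S)-4-methylhex-5-en-1-ol
Conditions: O3 (1 equiv, Sudan III end point), CH2Cl2–MeOH, −78 °C; NaBH4, −78 → 0 °C
Reagents that add atoms: ozone [O-][O+]=O
Why: Chemoselective ozonolysis with reductive work-up, in which the electron-rich trisubstituted olefin is consumed well before the vinyl group and the chiral-pool stereocentre (future C4) is not touched.

Step 2
Reactants: 2 (4S)-4-methylhex-5-en-1-ol
Product: 3 tert-butyl(dimethyl){[(4S)-4-methylhex-5-en-1-yl]oxy}silane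
Conditions: TBSCl, imidazole, DMF, rt
Reagents that add atoms: tert-butyldimethylsilyl chloride CC(C)(C)[Si](C)(C)Cl
Why: Standard silylation of a primary alcohol, needed so that the hydroxyl cannot capture the bromonium ion in the next step.

Step 3
Reactants: 3 tert-butyl(dimethyl){[(4S)-4-methylhex-5-en-1-yl]oxy}silane
Product: 6 tert-butyl(dimethyl){[(4S)-4-methylhex-5-yn-1-yl]oxy}silane, via vicinal dibromide 4 (not isolated), via sodium acetylide 5 (not isolated)
Conditions: Br2, CH2Cl2, −78 °C; crude, NaNH2 (3.5 equiv), NH3(l)–THF, −33 °C; H2O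
Reagents that add atoms: bromine BrBr (in 4 only); sodium amide [Na+].[NH2-] (Na in 5 only)
Why: Alkene-to-alkyne conversion by bromination and double E2 dehydrobromination, in which the alkyne is stored at once as its acetylide, so alkyne–allene isomerisation is blocked and the propargylic stereocentre is kept.

Step 4
Reactants: 6 tert-butyl(dimethyl){[(4S)-4-methylhex-5-yn-1-yl]oxy}silane
Product: 9 (4S)-1,7-bis(tert-butyldimethylsilyloxy)-4-methylhept-2-yne, via lithium acetylide 7 (not isolated), via lithium propargylic alkoxide 8 (not isolated)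
Conditions: n-BuLi, THF, −78 °C; (CH2O)n, −78 °C → rt; TBSCl, DMAP (cat.), 0 °C → rt
Reagents that add atoms: n-butyllithium [Li]CCCC (Li in 7 and 8 only); formaldehyde (as paraformaldehyde) C=O; tert-butyldimethylsilyl chloride CC(C)(C)[Si](C)(C)Cl
Why: Acetylide addition to formaldehyde brings in C14, and the alkoxide is silylated in the same flask, both routine operations on terminal alkynes.

Step 5
Reactants: 10 (S)-1-(2,4,6-triisopropylphenyl)ethanol; 11 allyl bromide
Product: 13 allyl (S)-1-(2,4,6-triisopropylphenyl)ethyl ether, via potassium alkoxide 12 (not isolated)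
Conditions: KH, THF, 0 °C; allyl bromide, Bu4NI (cat.), rt
Reagents that add atoms: potassium hydride [K+].[H-] (K in 12 only)
Why: Williamson ether synthesis on the alkoxide, in which the benzylic C–O bond of the auxiliary is not broken and its configuration is retained.

Step 6
Reactants: 13 allyl (S)-1-(2,4,6-triisopropylphenyl)ethyl ether; 14 methyl acrylate
Product: 15 methyl (E)-4-[(S)-1-(2,4,6-triisopropylphenyl)ethoxy]but-2-enoate
Conditions: Hoveyda–Grubbs II (3 mol %), methyl acrylate (3 equiv), CH2Cl2, 40 °C
Reagents that add atoms: none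
Why: Olefin cross metathesis of a terminal allyl ether with an acrylate, a pairing that reliably gives the E-enoate and is driven by loss of ethene.

Step 7
Reactants: 15 methyl (E)-4-[(S)-1-(2,4,6-triisopropylphenyl)ethoxy]but-2-enoate
Product: 17 methyl (Z)-4-[(S)-1-(2,4,6-triisopropylphenyl)ethoxy]but-3-enoate, via lithium dienolate 16 (not isolated)
Conditions: LDA, THF–DMPU, −78 °C; AcOH, −78 °C
Reagents that add atoms: lithium diisopropylamide [Li+].CC(C)[N-]C(C)C (Li in 16 only)
Why: Deconjugative isomerisation (kinetic γ-deprotonation, then α-protonation of the extended enolate), which with E-2-enoates is known to give the Z-3-enoate, here the Z-enol ether needed for the cis C7/C8 relationship.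

Step 8
Reactants: 17 methyl (Z)-4-[(S)-1-(2,4,6-triisopropylphenyl)ethoxy]but-3-enoate; 18 trichloroacetyl chloride
Product: 21 methyl 2-[(1R,2R)-4-oxo-2-{(S)-1-(2,4,6-triisopropylphenyl)ethoxy}cyclobutyl]acetate, via dichloroketene 19 (not isolated), via dichlorocyclobutanone 20 (not isolated)
Conditions: Cl3CCOCl, Zn–Cu, Et2O, 0 °C → rt; filter; Zn, AcOH, rt
Reagents that add atoms: none
Why: Ketene–enol ether (2+2) cycloaddition and zinc dechlorination, in which the ketene carbonyl carbon (C6) bonds to the nucleophilic β-carbon C7 and CCl2 (C9) to the oxygen-bearing C8, the Z-geometry is transferred suprafacially into the cis C7/C8 pair, and the triisopropylphenyl group (s-trans enol ether, carbinol C–H eclipsed with the vinyl C–O bond) shields one face so that the (7R,8R) series should form.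

Step 9
Reactants: 21 methyl 2-[(1R,2R)-4-oxo-2-{(S)-1-(2,4,6-triisopropylphenyl)ethoxy}cyclobutyl]acetate
Product: 23 (1R,5R)-2-oxabicyclo[3.2.0]heptane-3,6-dione, via hydroxy ester 22 (not isolated)
Conditions: CF3CO2H, CH2Cl2, 0 °C
Reagents that add atoms: none
Why: Acidolysis of the hindered benzylic ether (E1 loss of the 1-arylethyl cation as the styrene) frees O8, which sits cis to the acetate arm and should close the γ-lactone by acid-catalysed transesterification (5-exo-trig) before the β-hydroxy ketone can open by retro-aldol cleavage.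

Step 10
Reactants: 23 (1R,5R)-2-oxabicyclo[3.2.0]heptane-3,6-dione; 9 (4S)-1,7-bis(tert-butyldimethylsilyloxy)-4-methylhept-2-yne
Product: 24 (4S,7R,8R)-1,14-bis(tert-butyldimethylsilyloxy)-6-oxo-1,10-secoeudesm-5(10)-en-12,8-olide
Conditions: Ni(cod)2 (10 mol %), IPr (12 mol %), toluene, 60 → 80 °C, 9 added by syringe pump
Reagents that add atoms: none
Why: Proposed new method: Ni(0) binds the alkyne and, from the convex face, the strained C6 carbonyl of 23 and couples them oxidatively to a spiro oxanickelacyclopentene (C5–C6 bond); β-carbon elimination then breaks C6–C9 with release of the four-ring strain, and C(sp2)–C(sp3) reductive elimination joins C9 to C10, so the ring C6–C7–C8–C9 grows by the two alkyne carbons into ring B. The closest known reaction type is the nickel(0)-catalysed intermolecular insertion of internal alkynes into cyclobutanones and azetidin-3-ones (formal [4+2]); new are the 2,3-fused, β-acyloxy-substituted ketone and the requirement that the branched alkyne terminus ends next to the carbonyl group. The only ring closed is the cyclohexenone, closed by reductive elimination from a seven-membered nickelacycle, not by a nucleophile–electrophile closure. No stereocentre is created: C7 and C8 are untouched because only C6–C9 breaks, and C4 is a spectator, so the ring/side-chain relationship follows from joining two enantiopure halves. Site selectivity should follow from β-carbon elimination of the unsubstituted C9 (primary alkyl–nickel) rather than the substituted C7, as found for 2-substituted azetidin-3-ones. Alkyne orientation is the critical selectivity: the very bulky carbene ligand should push the sec-alkyl terminus away from nickel onto the C–C-forming carbon, as in ligand-size-controlled nickel aldehyde–alkyne couplings, where it meets only the tied-back four-membered ketone, while the inductively withdrawing CH2OTBS terminus favours the Ni–C10 bond.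

Step 11
Reactants: 24 (4S,7R,8R)-1,14-bis(tert-butyldimethylsilyloxy)-6-oxo-1,10-secoeudesm-5(10)-en-12,8-olide
Product: 25 (4S,6S,7S,8R)-1,14-bis(tert-butyldimethylsilyloxy)-6-hydroxy-1,10-secoeudesm-5(10)-en-12,8-olide
Conditions: (R)-Me-CBS (0.5 equiv), BH3·SMe2, THF, −30 °C; MeOH, then H2O
Reagents that add atoms: none
Why: Corey–Bakshi–Shibata 1,2-reduction under reagent control, with the tetrasubstituted C5 alkenyl branch as the large and C7 as the small ketone substituent, so that the (R)-oxazaborolidine should set (6S) with O6 trans to C11, which is also the result of axial attack on the conformer with C11 equatorial.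

Step 12
Reactants: 25 (4S,6S,7S,8R)-1,14-bis(tert-butyldimethylsilyloxy)-6-hydroxy-1,10-secoeudesm-5(10)-en-12,8-olide
Product: 29 (4S,6S,7S,8R)-1,14-bis(tert-butyldimethylsilyloxy)-6-hydroxy-1,10-secoeudesma-5(10),11(13)-dien-12,8-olide, via dilithio alkoxide enolate 26 (not isolated), via Mannich base 27 (not isolated), via methiodide 28 (not isolated)
Conditions: LDA (2.5 equiv), THF, −78 °C; CH2=NMe2+ I−, −78 → 0 °C; H2O; MeI, MeOH, rt; aq NaHCO3, CH2Cl2
Reagents that add atoms: Eschenmoser's salt C=[N+](C)C.[I-]; iodomethane CI (in 28 only); lithium diisopropylamide [Li+].CC(C)[N-]C(C)C (Li in 26 only)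
Why: Mannich aminomethylation of the lactone enolate (the C6 alkoxide rides along), N-methylation and Hofmann-type elimination, the standard α-methylenation of γ-lactones, in which the transient C11 centre (convex-face attack) is destroyed again and no leaving group sits β to the enolate.

Step 13
Reactants: 29 (4S,6S,7S,8R)-1,14-bis(tert-butyldimethylsilyloxy)-6-hydroxy-1,10-secoeudesma-5(10),11(13)-dien-12,8-olide; 30 angelic acid [(Z)-2-methylbut-2-enoic acid]
Product: 32 1,14-bis-O-(tert-butyldimethylsilyl)eriolangin (4S,6S,7R,8R), via mixed anhydride 31 (not isolated)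
Conditions: 30, 2,4,6-trichlorobenzoyl chloride, Et3N, toluene, rt; then 29, toluene, 75 °C (no DMAP)
Reagents that add atoms: 2,4,6-trichlorobenzoyl chloride O=C(Cl)c1c(Cl)cc(Cl)cc1Cl (in 31 only)
Why: Yamaguchi esterification, in which the mixed anhydride acylates the hindered C6 hydroxyl at the less hindered angeloyl carbonyl without a nucleophilic catalyst, conditions under which the Z-2-methylbut-2-enoyl unit keeps its geometry, and C6 keeps its configuration because its C–O bond is not broken.

Step 14
Reactants: 32 1,14-bis-O-(tert-butyldimethylsilyl)eriolangin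
Product: 33 eriolangin (4S,6S,7R,8R)
Conditions: HF·pyridine, pyridine–THF, 0 °C → rt
Reagents that add atoms: none
Why: Fluoride-mediated cleavage of the two primary silyl ethers under buffered, non-basic conditions that should leave the α-methylene lactone, the allylic angelate and all four stereocentres untouched.

Compound list
1 | (S)-β-citronellene | C=C[C@@H](C)CCC=C(C)C | starting material
2 | (4S)-4-methylhex-5-en-1-ol | C=C[C@@H](C)CCCO | intermediate
3 | tert-butyl(dimethyl){[(4S)-4-methylhex-5-en-1-yl]oxy}silane | C=C[C@@H](C)CCCO[Si](C)(C)C(C)(C)C | intermediate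
4 | (4S)-5,6-dibromo-4-methylhexyl TBS ether (C5 epimers) | BrCC(Br)[C@@H](C)CCCO[Si](C)(C)C(C)(C)C | intermediate
5 | sodium acetylide of 6 | [Na+].[C-]#C[C@@H](C)CCCO[Si](C)(C)C(C)(C)C | intermediate
6 | tert-butyl(dimethyl){[(4S)-4-methylhex-5-yn-1-yl]oxy}silane | C#C[C@@H](C)CCCO[Si](C)(C)C(C)(C)C | intermediate
7 | lithium acetylide of 6 | [Li+].[C-]#C[C@@H](C)CCCO[Si](C)(C)C(C)(C)C | intermediate
8 | lithium (4S)-7-(tert-butyldimethylsilyloxy)-4-methylhept-2-yn-1-olate | [Li+].[O-]CC#C[C@@H](C)CCCO[Si](C)(C)C(C)(C)C | intermediate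
9 | (4S)-1,7-bis(tert-butyldimethylsilyloxy)-4-methylhept-2-yne | CC(C)(C)[Si](C)(C)OCC#C[C@@H](C)CCCO[Si](C)(C)C(C)(C)C | intermediate
10 | (S)-1-(2,4,6-triisopropylphenyl)ethanol | O[C@@H](C)c1c(C(C)C)cc(C(C)C)cc1C(C)C | starting material
11 | allyl bromide | C=CCBr | starting material
12 | potassium alkoxide of 10 | [K+].[O-][C@@H](C)c1c(C(C)C)cc(C(C)C)cc1C(C)C | intermediate
13 | allyl (S)-1-(2,4,6-triisopropylphenyl)ethyl ether | C=CCO[C@@H](C)c1c(C(C)C)cc(C(C)C)cc1C(C)C | intermediate
14 | methyl acrylate | C=CC(=O)OC | starting material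
15 | methyl (E)-4-[(S)-1-(2,4,6-triisopropylphenyl)ethoxy]but-2-enoate | COC(=O)/C=C/CO[C@@H](C)c1c(C(C)C)cc(C(C)C)cc1C(C)C | intermediate
16 | lithium dienolate of 15 | [Li+].[O-]C(OC)=C/C=C\O[C@@H](C)c1c(C(C)C)cc(C(C)C)cc1C(C)C | intermediate
17 | methyl (Z)-4-[(S)-1-(2,4,6-triisopropylphenyl)ethoxy]but-3-enoate | COC(=O)C/C=C\O[C@@H](C)c1c(C(C)C)cc(C(C)C)cc1C(C)C | intermediate
18 | trichloroacetyl chloride | ClC(Cl)(Cl)C(Cl)=O | starting material
19 | dichloroketene | ClC(Cl)=C=O | intermediate
20 | methyl 2-[(1R,2S)-3,3-dichloro-4-oxo-2-{(S)-1-(2,4,6-triisopropylphenyl)ethoxy}cyclobutyl]acetate | COC(=O)C[C@H]1C(=O)C(Cl)(Cl)[C@H]1O[C@@H](C)c2c(C(C)C)cc(C(C)C)cc2C(C)C | intermediate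
21 | methyl 2-[(1R,2R)-4-oxo-2-{(S)-1-(2,4,6-triisopropylphenyl)ethoxy}cyclobutyl]acetate | COC(=O)C[C@H]1C(=O)C[C@H]1O[C@@H](C)c2c(C(C)C)cc(C(C)C)cc2C(C)C | intermediate
22 | methyl 2-[(1R,2R)-2-hydroxy-4-oxocyclobutyl]acetate | COC(=O)C[C@H]1C(=O)C[C@H]1O | intermediate
23 | (1R,5R)-2-oxabicyclo[3.2.0]heptane-3,6-dione (cis-fused) | C1C(=O)O[C@@H]2CC(=O)[C@H]12 | intermediate
24 | (4S,7R,8R)-1,14-bis(TBSO)-6-oxo-1,10-secoeudesm-5(10)-en-12,8-olide | C1C(=O)O[C@@H]2CC(CO[Si](C)(C)C(C)(C)C)=C([C@@H](C)CCCO[Si](C)(C)C(C)(C)C)C(=O)[C@H]12 | intermediate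
25 | (4S,6S,7S,8R)-1,14-bis(TBSO)-6-hydroxy-1,10-secoeudesm-5(10)-en-12,8-olide | C1C(=O)O[C@@H]2CC(CO[Si](C)(C)C(C)(C)C)=C([C@@H](C)CCCO[Si](C)(C)C(C)(C)C)[C@@H](O)[C@H]12 | intermediate
26 | dilithio C6-alkoxide/lactone enolate of 25 | C1=C([O-])O[C@@H]2CC(CO[Si](C)(C)C(C)(C)C)=C([C@@H](C)CCCO[Si](C)(C)C(C)(C)C)[C@@H]([O-])[C@H]12.[Li+].[Li+] | intermediate
27 | (11S)-13-(dimethylamino) derivative of 25 (Mannich base) | CN(C)C[C@H]1C(=O)O[C@@H]2CC(CO[Si](C)(C)C(C)(C)C)=C([C@@H](C)CCCO[Si](C)(C)C(C)(C)C)[C@@H](O)[C@H]12 | intermediate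
28 | trimethylammonium iodide of 27 | C[N+](C)(C)C[C@H]1C(=O)O[C@@H]2CC(CO[Si](C)(C)C(C)(C)C)=C([C@@H](C)CCCO[Si](C)(C)C(C)(C)C)[C@@H](O)[C@H]12.[I-] | intermediate
29 | (4S,6S,7S,8R)-1,14-bis(TBSO)-6-hydroxy-1,10-secoeudesma-5(10),11(13)-dien-12,8-olide | C=C1C(=O)O[C@@H]2CC(CO[Si](C)(C)C(C)(C)C)=C([C@@H](C)CCCO[Si](C)(C)C(C)(C)C)[C@@H](O)[C@H]12 | intermediate
30 | angelic acid | C/C=C(/C)C(=O)O | starting material
31 | angelic 2,4,6-trichlorobenzoic anhydride | C/C=C(/C)C(=O)OC(=O)c1c(Cl)cc(Cl)cc1Cl | intermediate
32 | 1,14-bis-O-TBS-eriolangin | C=C1C(=O)O[C@@H]2CC(CO[Si](C)(C)C(C)(C)C)=C([C@@H](C)CCCO[Si](C)(C)C(C)(C)C)[C@@H](OC(=O)/C(C)=C\C)[C@H]12 | intermediate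
33 | eriolangin | C=C1C(=O)O[C@@H]2CC(CO)=C([C@@H](C)CCCO)[C@@H](OC(=O)/C(C)=C\C)[C@H]12 | target

Total step count: 14. Longest linear sequence: 10 steps (steps 5–14, from 10); the alkyne branch (steps 1–4) joins at step 10.

Steps most likely to fail

Step 10 (Proposed new method). Several processes are at risk.
- The alkyne may insert in the opposite orientation, with the sec-alkyl terminus next to nickel.
- The alkyl–nickel intermediate may lose the β-acyloxy group at C8.
- The β-acyloxy enone may aromatise by elimination at the reaction temperature.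
- The alkyne may oligomerise.

The fallback uses known chemistry and runs from 6 and 23 back to 25. Compound 6 is C-silylated (n-BuLi, Me3SiCl) to the 1-silylalkyne F1. Nickel(0)/PCy3-catalysed insertion into 23 relies on the expected orientation of 1-silylalkynes in nickel(0) oxidative couplings, in which the silicon-bearing carbon bonds to the CH2, and gives the 10-silyl enone F2. CBS reduction as in step 11 gives the allylic alcohol F3. Iododesilylation (NIS, hexafluoroisopropanol) gives the vinyl iodide F4. Stille coupling with tributyl[(tert-butyldimethylsilyloxy)methyl]stannane brings in C14 and returns 25.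

Step 11. Facial selectivity may be poor if the catalyst and the convex-face bias of the cis-fused bicycle are mismatched, and the lactone may migrate to O6 in the product. The fallback runs from 24 back to 25. Luche reduction under substrate control from the convex face gives the 6-epi alcohol F5. Mitsunobu inversion with 4-nitrobenzoic acid gives the (6S)-4-nitrobenzoate F6. Mild methanolysis (K2CO3, MeOH, 0 °C) returns 25.

Step 13. Slow acylation of the hindered C6 hydroxyl may leave time for Z-to-E isomerisation of the activated angeloyl unit. The fallback runs from 29 back to 32. Carbodiimide esterification with 2-[bis(2,2,2-trifluoroethoxy)phosphoryl]propanoic acid gives the phosphonopropionate F7. Still–Gennari olefination (KHMDS, 18-crown-6, THF, −78 °C; acetaldehyde) then builds the Z-trisubstituted olefin on the ester already in place and returns 32.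

Further compounds
F1 | step 10 | (4S)-6-(tert-butyldimethylsilyloxy)-3-methyl-1-(trimethylsilyl)hex-1-yne | C[Si](C)(C)C#C[C@@H](C)CCCO[Si](C)(C)C(C)(C)C
F2 | step 10 | 10-trimethylsilyl-14-nor analogue of enone 24 | C1C(=O)O[C@@H]2CC([Si](C)(C)C)=C([C@@H](C)CCCO[Si](C)(C)C(C)(C)C)C(=O)[C@H]12
F3 | step 10 | (6S)-allylic alcohol from F2 | C1C(=O)O[C@@H]2CC([Si](C)(C)C)=C([C@@H](C)CCCO[Si](C)(C)C(C)(C)C)[C@@H](O)[C@H]12
F4 | step 10 | 10-iodo allylic alcohol | C1C(=O)O[C@@H]2CC(I)=C([C@@H](C)CCCO[Si](C)(C)C(C)(C)C)[C@@H](O)[C@H]12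
F5 | step 11 | 6-epi-25 | C1C(=O)O[C@@H]2CC(CO[Si](C)(C)C(C)(C)C)=C([C@@H](C)CCCO[Si](C)(C)C(C)(C)C)[C@H](O)[C@H]12
F6 | step 11 | 6-O-(4-nitrobenzoyl)-25 | C1C(=O)O[C@@H]2CC(CO[Si](C)(C)C(C)(C)C)=C([C@@H](C)CCCO[Si](C)(C)C(C)(C)C)[C@@H](OC(=O)c3ccc(cc3)[N+](=O)[O-])[C@H]12
F7 | step 13 | 6-O-{2-[bis(2,2,2-trifluoroethoxy)phosphoryl]propanoyl}-29 | C=C1C(=O)O[C@@H]2CC(CO[Si](C)(C)C(C)(C)C)=C([C@@H](C)CCCO[Si](C)(C)C(C)(C)C)[C@@H](OC(=O)C(C)P(=O)(OCC(F)(F)F)OCC(F)(F)F)[C@H]12
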